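**Plan**
1. The retrosynthesis first cuts the depside ester bond between the ring A carbonyl carbon and O4 of ring B. It then cuts the ring B bonds C3–C4 and C5–C6.
2. Enabling feature: on ring B the carboxyl carbon (C1), the oxygen (C2) and the propyl group (C6) sit on three neighbouring ring atoms. This is the pattern of C5, C4 and C6 of a 2-pyrone-5-carboxylate, and C4–O with C5–H are the two carbons of a ketene acetal.
3. Ring B, forward: acylation of an acetonedicarboxylate and lactonisation give the pyrone ring. Cycloaddition with loss of CO2 and methanol turns it into the benzene ring, which is then reworked to a benzyl ester with free phenols.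
4. Ring A, forward: purchased 5-propylresorcinol already holds the ring. It is formylated, benzylated at O4, methylated at O2 and oxidised to the acid.
5. The halves are joined at O4 of ring B, and one hydrogenolysis removes both benzyl groups.
6. Stereochemistry: the target has no stereocentre and no stereogenic double bond, so none has to be set.

Key step: step 4

Assumption: pyrone atoms are counted from the ring oxygen (O1) with the lactone carbonyl as C2. 1,1-Dimethoxyethene and 5-propylbenzene-1,3-diol are taken as purchasable.

**Step 1**
Reactants: 1 dimethyl 3-oxopentanedioate; 2 butanoyl chloride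
Product: 3 dimethyl 2-butanoyl-3-oxopentanedioate
Conditions: MgCl2 (1 equiv), pyridine (2 equiv), CH2Cl2, 0 °C; then 2 (1 equiv), 0 °C → rt; 1 M HCl wash
Reagents that add atoms: none
Why: Chelation to magnesium makes a methylene C–H of the β-keto diester acidic enough for pyridine, and the chelated enolate undergoes C-acylation by the acid chloride (soft-enolisation acylation of a β-keto ester), after which the more acidic tricarbonyl product holds the second equivalent of base and resists further acylation.

**Step 2**
Reactants: 3 dimethyl 2-butanoyl-3-oxopentanedioate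
Product: 4 methyl 4-hydroxy-2-oxo-6-propyl-2H-pyran-5-carboxylate
Conditions: DBU (1.1 equiv), toluene, 80 °C; then 1 M HCl
Reagents that add atoms: none
Why: The enolate oxygen of the butanoyl group can reach the ester of the unsubstituted CH2CO2Me arm through a six-membered transition state, so base-promoted lactonisation of this 3,5-dioxo ester (6-exo-trig acyl substitution with loss of methanol) closes the 4-hydroxy-2-pyrone and is driven by formation of the stabilised pyronate anion.

**Step 3**
Reactants: 4 methyl 4-hydroxy-2-oxo-6-propyl-2H-pyran-5-carboxylate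
Product: 5 methyl 4-methoxy-2-oxo-6-propyl-2H-pyran-5-carboxylate
Conditions: Me2SO4 (1.2 equiv), K2CO3, acetone, reflux
Reagents that add atoms: dimethyl sulfate, COS(=O)(=O)OC
Why: Williamson-type O-alkylation of 4-hydroxy-2-pyrones with a hard methylating agent and K2CO3 is known to fall on the C4 oxygen and to give the 4-methoxy-2-pyrone rather than the 2-methoxy-4-pyrone.

**Step 4**
Reactants: 5 methyl 4-methoxy-2-oxo-6-propyl-2H-pyran-5-carboxylate; 6 1,1-dimethoxyethene
Product: 9 methyl 2,4-dimethoxy-6-propylbenzoate, via bridged lactone adduct 7 (not isolated), via trimethoxycyclohexadiene ester 8 (not isolated)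
Conditions: 6 (5 equiv), toluene, base-washed sealed tube, 150 °C
Reagents that add atoms: none
Why: The pyrone acts as an electron-poor diene (C3=C4–C5=C6) whose C6 is the acceptor terminus of both the C5 ester and the C2 lactone carbonyl, so the nucleophilic CH2 of 6 bonds there first and the developing dimethoxycarbenium centre is caught by C3 in a concerted but strongly asynchronous inverse-electron-demand Diels–Alder reaction that gives 7. Retro-Diels–Alder loss of CO2 from 7 gives diene 8, and 1,2-elimination of methanol from its CH2–C(OMe)2 unit gives arene 9. The closest known reaction type is the conversion of 2-pyrone-5-carboxylates and 2-pyrone-3-carboxylates into alkoxybenzoates with ketene acetals. Ring B closes by an intermolecular (4+2) cycloaddition that forms its C5–C6 and C3–C4 bonds, with four ring carbons coming from the pyrone and two from 6. The two bridgehead stereocentres of 7 are locked to each other by the bicycle, arise as a racemate and vanish on aromatisation, so no stereocontrol is required. The step needs regioselectivity, which the substrate secures twice because the C5 ester marks C6 as the electrophilic end and the C4 methoxy group makes C3 the nucleophilic end, while the slower rate caused by that donor and by the C6 propyl group is met with excess 6 and high temperature.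

**Step 5**
Reactants: 9 methyl 2,4-dimethoxy-6-propylbenzoate
Product: 10 2,4-dimethoxy-6-propylbenzoic acid
Conditions: KOH, DMSO–H2O, 100 °C; then 2 M HCl, 0 °C
Reagents that add atoms: potassium hydroxide, [K+].[OH-]
Why: Saponification of a 2,6-disubstituted benzoate is slow in aqueous alcohol but proceeds with the poorly solvated hydroxide available in DMSO, and the aryl methyl ethers are inert to base.

**Step 6**
Reactants: 10 2,4-dimethoxy-6-propylbenzoic acid
Product: 11 2,4-dihydroxy-6-propylbenzoic acid (divaric acid)
Conditions: BBr3 (4 equiv), CH2Cl2, −78 °C → rt; then ice-water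
Reagents that add atoms: none
Why: BBr3 cleaves aryl methyl ethers by coordination to oxygen and bromide attack on the methyl carbon (Lewis acid ether cleavage), the C2 ether being helped by chelation to the carboxyl group, and working at or below room temperature should keep the electron-rich acid from losing CO2.

**Step 7**
Reactants: 11 2,4-dihydroxy-6-propylbenzoic acid
Product: 12 benzyl 2,4-dihydroxy-6-propylbenzoate
Conditions: BnBr (1.05 equiv), KHCO3, DMF, rt
Reagents that add atoms: benzyl bromide, BrCc1ccccc1
Why: KHCO3 deprotonates only the carboxylic acid, so SN2 alkylation of the carboxylate by benzyl bromide gives the ester and leaves both phenols free.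

**Step 8**
Reactants: 13 5-propylbenzene-1,3-diol
Product: 15 2,4-dihydroxy-6-propylbenzaldehyde, via aryl iminium chloride 14 (not isolated)
Conditions: POCl3, DMF, 0 °C → rt; then ice-water
Reagents that add atoms: N,N-dimethylformamide, CN(C)C=O; water, O
Why: Vilsmeier–Haack formylation of 5-alkylresorcinols takes place at the position ortho to one hydroxyl and para to the other, as established for the methyl and pentyl homologues, and hydrolysis of iminium salt 14 frees the aldehyde.

**Step 9**
Reactants: 15 2,4-dihydroxy-6-propylbenzaldehyde
Product: 16 4-(benzyloxy)-2-hydroxy-6-propylbenzaldehyde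
Conditions: BnBr (1.0 equiv), K2CO3 (1.0 equiv), acetone, rt → 40 °C
Reagents that add atoms: benzyl bromide, BrCc1ccccc1
Why: The C2 hydroxyl is held in a hydrogen bond to the aldehyde and is the less acidic and less nucleophilic of the two, so a Williamson etherification with one equivalent of benzyl bromide falls on the C4 hydroxyl.

**Step 10**
Reactants: 16 4-(benzyloxy)-2-hydroxy-6-propylbenzaldehyde
Product: 17 4-(benzyloxy)-2-methoxy-6-propylbenzaldehyde
Conditions: MeI, K2CO3, DMF, 40 °C
Reagents that add atoms: iodomethane, CI
Why: With O4 blocked, Williamson methylation in a dipolar aprotic solvent alkylates the one remaining, chelated phenol.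

**Step 11**
Reactants: 17 4-(benzyloxy)-2-methoxy-6-propylbenzaldehyde
Product: 18 4-(benzyloxy)-2-methoxy-6-propylbenzoic acid
Conditions: NaClO2, NaH2PO4, 2-methyl-2-butene, t-BuOH–H2O, rt
Reagents that add atoms: sodium chlorite, [Na+].[O-]Cl=O
Why: The Pinnick oxidation converts hindered, electron-rich benzaldehydes into the acids without touching benzyl or methyl ethers, and the alkene scavenger removes HOCl before it can chlorinate the ring.

**Step 12**
Reactants: 18 4-(benzyloxy)-2-methoxy-6-propylbenzoic acid; 12 benzyl 2,4-dihydroxy-6-propylbenzoate
Product: 20 benzyl 4-{[4-(benzyloxy)-2-methoxy-6-propylbenzoyl]oxy}-2-hydroxy-6-propylbenzoate, via aroyl trifluoroacetate 19 (not isolated)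
Conditions: (CF3CO)2O, toluene, rt
Reagents that add atoms: none
Why: Trifluoroacetic anhydride turns the hindered, electron-rich acid into mixed anhydride 19, a strongly activated acyl donor, and esterification takes place at the C4 hydroxyl of 12 because the C2 hydroxyl is hydrogen-bonded to the neighbouring benzyl ester and shielded by it, the usual outcome of mixed-anhydride depside couplings.

**Step 13**
Reactants: 20 benzyl 4-{[4-(benzyloxy)-2-methoxy-6-propylbenzoyl]oxy}-2-hydroxy-6-propylbenzoate
Product: 21 2-hydroxy-4-[(4-hydroxy-2-methoxy-6-propylbenzoyl)oxy]-6-propylbenzoic acid (target)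
Conditions: H2 (1 atm), 10% Pd/C, EtOAc, rt
Reagents that add atoms: none
Why: Catalytic hydrogenolysis cleaves the benzyl ester and the benzyl ether together under neutral conditions that leave the depside ester, the methyl ether and the decarboxylation-prone acid untouched.

**Compound list**
1 | dimethyl 3-oxopentanedioate | COC(=O)CC(=O)CC(=O)OC | starting material
2 | butanoyl chloride | CCCC(=O)Cl | starting material
3 | dimethyl 2-butanoyl-3-oxopentanedioate (largely enolised; C2 is configurationally labile, no configuration assigned) | CCCC(=O)C(C(=O)OC)C(=O)CC(=O)OC | intermediate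
4 | methyl 4-hydroxy-2-oxo-6-propyl-2H-pyran-5-carboxylate | CCCC1=C(C(=O)OC)C(O)=CC(=O)O1 | intermediate
5 | methyl 4-methoxy-2-oxo-6-propyl-2H-pyran-5-carboxylate | CCCC1=C(C(=O)OC)C(OC)=CC(=O)O1 | intermediate
6 | 1,1-dimethoxyethene | C=C(OC)OC | starting material
7 | methyl 5,8,8-trimethoxy-3-oxo-1-propyl-2-oxabicyclo[2.2.2]oct-5-ene-6-carboxylate (racemic, one enantiomer drawn; bridgeheads C1 and C4 locked by the bicycle) | CCC[C@@]12OC(=O)[C@@H](C(OC)=C1C(=O)OC)C(OC)(OC)C2 | intermediate
8 | methyl 4,4,6-trimethoxy-2-propylcyclohexa-1,5-diene-1-carboxylate | CCCC1=C(C(=O)OC)C(OC)=CC(OC)(OC)C1 | intermediate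
9 | methyl 2,4-dimethoxy-6-propylbenzoate | CCCc1cc(OC)cc(OC)c1C(=O)OC | intermediate
10 | 2,4-dimethoxy-6-propylbenzoic acid | CCCc1cc(OC)cc(OC)c1C(=O)O | intermediate
11 | 2,4-dihydroxy-6-propylbenzoic acid (divaric acid) | CCCc1cc(O)cc(O)c1C(=O)O | intermediate
12 | benzyl 2,4-dihydroxy-6-propylbenzoate | CCCc1cc(O)cc(O)c1C(=O)OCc1ccccc1 | intermediate
13 | 5-propylbenzene-1,3-diol | CCCc1cc(O)cc(O)c1 | starting material
14 | [(2,4-dihydroxy-6-propylphenyl)methylidene]dimethyliminium chloride | CCCc1cc(O)cc(O)c1C=[N+](C)C.[Cl-] | intermediate
15 | 2,4-dihydroxy-6-propylbenzaldehyde | CCCc1cc(O)cc(O)c1C=O | intermediate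
16 | 4-(benzyloxy)-2-hydroxy-6-propylbenzaldehyde | CCCc1cc(OCc2ccccc2)cc(O)c1C=O | intermediate
17 | 4-(benzyloxy)-2-methoxy-6-propylbenzaldehyde | CCCc1cc(OCc2ccccc2)cc(OC)c1C=O | intermediate
18 | 4-(benzyloxy)-2-methoxy-6-propylbenzoic acid | CCCc1cc(OCc2ccccc2)cc(OC)c1C(=O)O | intermediate
19 | 4-(benzyloxy)-2-methoxy-6-propylbenzoic trifluoroacetic anhydride | CCCc1cc(OCc2ccccc2)cc(OC)c1C(=O)OC(=O)C(F)(F)F | intermediate
20 | benzyl 4-{[4-(benzyloxy)-2-methoxy-6-propylbenzoyl]oxy}-2-hydroxy-6-propylbenzoate | CCCc1cc(OC(=O)c2c(CCC)cc(OCc3ccccc3)cc2OC)cc(O)c1C(=O)OCc1ccccc1 | intermediate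
21 | 2-hydroxy-4-[(4-hydroxy-2-methoxy-6-propylbenzoyl)oxy]-6-propylbenzoic acid | CCCc1cc(OC(=O)c2c(CCC)cc(O)cc2OC)cc(O)c1C(=O)O | target

**Step count**
Total step count: 13.
Longest linear sequence: 9 steps (steps 1–7, 12 and 13).

**Steps most likely to fail**

1. Step 4. The donor at C4 and the alkyl group at C6 raise the barrier of the cycloaddition. Thermal decay or oligomerisation of the ketene acetal may therefore outrun ring formation. The fallback sets out from 16 and comes back at 11, taking ring B from the purchased resorcinol instead of building it. Pinnick oxidation of 16 (NaClO2, NaH2PO4, 2-methyl-2-butene, t-BuOH–H2O) should give 4-(benzyloxy)-2-hydroxy-6-propylbenzoic acid F1. Hydrogenolysis of F1 (H2, Pd/C, EtOAc) frees 11, which enters step 7.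

2. Step 6. The electron-rich free acid may undergo protodecarboxylation under the Lewis and Brønsted acidic conditions, or the C4 ether may be cleaved incompletely. The fallback sets out from 9 and comes back at 11, reversing the order so that the carboxyl group stays masked while the Lewis acid is present. BBr3 in CH2Cl2 (−78 → 0 °C) on ester 9 should give methyl 2,4-dihydroxy-6-propylbenzoate F2. This is saponified as its phenolate with aqueous KOH at reflux under N2 and acidified at 0 °C to give 11.

3. Step 1. Acylation may occur on oxygen or at both methylene groups, and the tricarbonyl product may be deacylated on work-up. The fallback sets out from 2 and comes back at 4, passing by 3 and step 2.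
   - Acylation of Meldrum's acid with 2 (pyridine, CH2Cl2, 0 °C) gives 5-(1-hydroxybutylidene)-2,2-dimethyl-1,3-dioxane-4,6-dione F3.
   - Methanolysis of F3 at reflux gives methyl 3-oxohexanoate F4.
   - Condensation of F4 with malonyl dichloride in CH2Cl2 at reflux closes the same pyrone 4, by C-acylation at the α-carbon and O-acylation of the enol.

**Further compounds**
F1 | step 4 | 4-(benzyloxy)-2-hydroxy-6-propylbenzoic acid | CCCc1cc(OCc2ccccc2)cc(O)c1C(=O)O
F2 | step 6 | methyl 2,4-dihydroxy-6-propylbenzoate | CCCc1cc(O)cc(O)c1C(=O)OC
F3 | step 1 | 5-(1-hydroxybutylidene)-2,2-dimethyl-1,3-dioxane-4,6-dione | CCCC(O)=C1C(=O)OC(C)(C)OC1=O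
F4 | step 1 | methyl 3-oxohexanoate | CCCC(=O)CC(=O)OC
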